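**Retrosynthetic overview** (rings: A hydroquinone, B five-membered ring fused to A, C methylcyclohexene, D cyclohexane-1,4-dione, E cyclopentanone bearing the isopropenyl group)
1. Ring A hydroquinone from its dimethyl ether; ring E by intramolecular Hosomi–Sakurai allylation of a ring D ene-dione; ring D by ring-closing metathesis between the two acyl carbons that sit on the adjacent quaternary carbons.
2. Both acyl carbons, ring B and ring C come from lactone 11, made from the flat coumarin 9 in one photochemical/thermal operation: crossed [2+2] of the coumarin C3=C4 bond with the peri styrenyl C=C (ring B plus a cyclobutane), then a [1,3] shift of the vinylcyclobutane that widens the four-membered ring by the two isopropenyl carbons to ring C.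
3. Enabling feature: in ring C the bond from the ring CH2 to the quaternary bridgehead carbon (bonded to ring A and to a ring D carbonyl) is allylic to the C(CH3)=CH unit, so that bridgehead, the quaternary bridge carbon, the benzylic CH and the vinylic CH are arranged as a vinylcyclobutane after a [1,3] shift. The ring A oxygen next to that bridgehead can also reach the bridging carbonyl carbon, so a coumarin lactone (a C–O bond absent from the target, cleaved in step 8) holds that carbon syn to ring A while both quaternary centres form.
4. Coumarin 9 comes from hydroquinone and a 2-allyl oxalacetate (Pechmann), then ortho-formylation, O-methylation, cross-metathesis and Wittig olefination.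
5. Order of ring formation: A (bought), lactone ring (temporary), B with the cyclobutane, C (from the cyclobutane), D, E.

Key step: step 7

Remark: the two side-chain alkenes of 8 to 16 are drawn E (both geometries converge in steps 7 and 12), and the sense of induction of the oxazaborolidine–AlBr3 catalyst is assumed by analogy with simpler coumarins (the mirror-image catalyst is equally accessible).

Step 1
Reactants: 1 ethyl pent-4-enoate; 2 diethyl oxalate
Product: 3 diethyl 2-oxo-3-(prop-2-enyl)butanedioate
Conditions: NaOEt, Et2O, 0 °C to rt; then aq HCl
Reagents that add atoms: none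
Why: Crossed Claisen condensation, in which the enolate of 1 acylates the non-enolisable oxalate and the acidic product enolate drives the equilibrium; the new stereocentre is lost as sp2 carbon in step 2.

Step 2
Reactants: 3 diethyl 2-oxo-3-(prop-2-enyl)butanedioate; 4 hydroquinone
Product: 5 ethyl 6-hydroxy-2-oxo-3-(prop-2-enyl)-2H-chromene-4-carboxylate
Conditions: MeSO3H, 40 °C
Reagents that add atoms: none
Why: Pechmann condensation (transesterification, ring hydroxyalkylation by the keto group, dehydration) should place the oxalyl ester at C-4 and the allyl group at C-3, and the symmetry of hydroquinone allows only one regioisomer.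

Step 3
Reactants: 5 ethyl 6-hydroxy-2-oxo-3-(prop-2-enyl)-2H-chromene-4-carboxylate
Product: 6 ethyl 5-formyl-6-hydroxy-2-oxo-3-(prop-2-enyl)-2H-chromene-4-carboxylate
Conditions: MgCl2, Et3N, (CH2O)n, MeCN, 80 °C; then aq HCl
Reagents that add atoms: formaldehyde (as paraformaldehyde), C=O
Why: Magnesium-phenoxide-directed ortho-formylation (Casnati–Skattebøl) should go to C-5, the ortho position with the higher double-bond character toward C-6, as electrophiles and Claisen rearrangements do in 6-hydroxy-4-methylcoumarins.

Step 4
Reactants: 6 ethyl 5-formyl-6-hydroxy-2-oxo-3-(prop-2-enyl)-2H-chromene-4-carboxylate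
Product: 7 ethyl 5-formyl-6-methoxy-2-oxo-3-(prop-2-enyl)-2H-chromene-4-carboxylate
Conditions: MeI, K2CO3, DMF, rt
Reagents that add atoms: iodomethane, CI
Why: Williamson methylation of the only phenol installs the ring A protecting group that is removed oxidatively in step 13.

Step 5
Reactants: 7 ethyl 5-formyl-6-methoxy-2-oxo-3-(prop-2-enyl)-2H-chromene-4-carboxylate
Product: 8 ethyl 5-formyl-6-methoxy-3-[(E)-3-methyl-4-(trimethylsilyl)but-2-enyl]-2-oxo-2H-chromene-4-carboxylate
Conditions: CH2=C(CH3)CH2SiMe3 (excess), second-generation Grubbs catalyst, CH2Cl2, 40 °C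
Reagents that add atoms: trimethyl(2-methylprop-2-enyl)silane, C=C(C)C[Si](C)(C)C
Why: Olefin cross-metathesis of the terminal allyl group with an excess of the 1,1-disubstituted allylsilane should give the trisubstituted allylsilane, the electron-poor tetrasubstituted coumarin C=C and the aldehyde being inert.

Step 6
Reactants: 8 ethyl 5-formyl-6-methoxy-3-[(E)-3-methyl-4-(trimethylsilyl)but-2-enyl]-2-oxo-2H-chromene-4-carboxylate
Product: 9 ethyl 6-methoxy-5-[(E)-3-methylbuta-1,3-dienyl]-3-[(E)-3-methyl-4-(trimethylsilyl)but-2-enyl]-2-oxo-2H-chromene-4-carboxylate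
Conditions: [CH2=C(CH3)CH2PPh3]Cl, KOtBu, THF, −78 to 0 °C
Reagents that add atoms: (2-methylprop-2-enyl)triphenylphosphonium chloride, C=C(C)C[P+](c1ccccc1)(c1ccccc1)c1ccccc1.[Cl-]
Why: Wittig olefination of the non-enolisable aryl aldehyde with the semi-stabilised allylic ylide should give the 1-aryl-3-methylbutadiene, any Z isomer being equilibrated under the irradiation of step 7.

Step 7
Reactants: 9 ethyl 6-methoxy-5-[(E)-3-methylbuta-1,3-dienyl]-3-[(E)-3-methyl-4-(trimethylsilyl)but-2-enyl]-2-oxo-2H-chromene-4-carboxylate
Product: 11 ring C lactone (lactone-bridged benzobicyclo[3.2.1]octadiene ethyl ester), via vinylcyclobutane photoadduct 10 (not isolated)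
Conditions: AlBr3-activated oxazaborolidine from (S)-diarylprolinol and an arylboronic acid (50 mol %), hν (420 nm), CH2Cl2, −75 °C; then Et3N, filtration (SiO2), toluene, 110 °C
Reagents that add atoms: none
Why: Proposed new method: the AlBr3-activated oxazaborolidine binds the lactone carbonyl of 9, shifts its absorption to the red and shields one face of the C3=C4 bond, so that selective excitation of the complex triggers a crossed intramolecular [2+2] photocycloaddition with the peri styrenyl C=C; the closest known reaction types are the chiral-Lewis-acid-catalysed intramolecular [2+2] photocycloaddition of coumarins, the crossed photocyclisation of ortho-divinylarenes to benzobicyclo[2.1.1]hexenes and the thermal vinylcyclobutane-to-cyclohexene rearrangement. Ring B closes first, as a five-membered ring by 1,5-bonding of C3 to the benzylic alkene carbon (the straight mode would need a benzocyclobutene), and the transoid allyl radical of the s-trans diene can then only close 1,4 at its inner carbon onto C4, which gives the vinylcyclobutane 10. On warming, the cyclobutane bond between the quaternary carbon that is benzylic and α to the ester and the isopropenyl-bearing CH homolyses and the diradical recloses at the CH2 terminus of the allyl radical, a [1,3] shift that widens the four-membered ring by two atoms to ring C and exchanges a bicyclo[2.1.1]hexene for a far less strained bicyclo[3.2.1]octadiene. The lactone forces the future bridging carbonyl carbon to the ring A side of the new quaternary bridge carbon, the bridged topology fixes both bridgeheads relative to it, and the face selection by the catalyst sets the absolute configuration of all three centres (the isopropenyl epimer of 10 is irrelevant because that carbon becomes sp2). The selectivities needed are crossed over straight addition (secured by the two-atom arene tether), cyclobutane over direct six-ring closure in the photochemical stage (secured by the s-trans diene), and cleavage of the doubly stabilised bond with reclosure to the six-membered ring in the thermal stage (secured by strain release, cleavage of the other benzylic ring bond being reversible or leading back to 9).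

Step 8
Reactants: 11 ring C lactone (lactone-bridged benzobicyclo[3.2.1]octadiene ethyl ester)
Product: 13 phenol bis(vinyl carbinol), via lactol aldehyde 12 (not isolated)
Conditions: i-Bu2AlH, CH2Cl2, −78 °C; then CH2=CHMgBr, THF, −78 to 0 °C; aq potassium sodium tartrate
Reagents that add atoms: vinylmagnesium bromide, C=C[Mg]Br
Why: Partial reduction at −78 °C should stop at the lactol aluminate and the hemiacetal aluminate of the hindered ester, both of which react as aldehydes with the vinyl Grignard reagent in the same flask; the carbinol epimers are inconsequential (both become carbonyls in step 11) and the lactone tether is cleaved here, freeing the ring A oxygen.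

Step 9
Reactants: 13 phenol bis(vinyl carbinol)
Product: 14 aryl dimethyl ether bis(vinyl carbinol)
Conditions: MeI, K2CO3, acetone, 50 °C
Reagents that add atoms: iodomethane, CI
Why: Chemoselective Williamson methylation of the phenol in the presence of two hindered secondary alcohols protects it against the oxidants and Lewis acid of steps 11 to 13.

Step 10
Reactants: 14 aryl dimethyl ether bis(vinyl carbinol)
Product: 15 ring D cyclohex-2-ene-1,4-diol
Conditions: second-generation Grubbs catalyst, CH2Cl2, 40 °C
Reagents that add atoms: none
Why: Ring-closing metathesis of the two monosubstituted allylic-alcohol alkenes should close ring D as a cis-cyclohexene, the trisubstituted ring C and allylsilane alkenes staying out.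

Step 11
Reactants: 15 ring D cyclohex-2-ene-1,4-diol
Product: 16 ring D ene-1,4-dione
Conditions: (COCl)2, DMSO, CH2Cl2, −78 °C; then Et3N, −78 to 0 °C
Reagents that add atoms: none
Why: Swern oxidation of both allylic alcohols should give the cis-ene-1,4-dione, and no centre can epimerise because both flanking carbons are quaternary.

Step 12
Reactants: 16 ring D ene-1,4-dione
Product: 17 O,O'-dimethyl ether of CNP0287617.1
Conditions: TiCl4, CH2Cl2, −78 °C; then aq NaHCO3
Reagents that add atoms: none
Why: Intramolecular Hosomi–Sakurai conjugate allylation, in which the γ-carbon of the allylsilane adds to the enone β-carbon lying α to the bridging carbonyl (five-membered closure to the bicyclo[3.2.1]octane, the other β-carbon needing a boat-like bicyclo[2.2.2] closure), loss of silicon gives the isopropenyl group regiospecifically, the ring-fusion CH is set by the bridged topology, and the open transition state should place the isopropenyl group exo because the endo side is blocked by the CH2 of the ring C bridge.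

Step 13
Reactants: 17 O,O'-dimethyl ether of CNP0287617.1
Product: 19 CNP0287617.1, via ring A quinone 18 (not isolated)
Conditions: (NH4)2Ce(NO3)6, MeCN/H2O, 0 °C; then aq Na2S2O4, EtOAc, rt
Reagents that add atoms: water, O
Why: Oxidative demethylation of the 1,4-dimethoxyarene gives the quinone, which dithionite reduces in the work-up to the hydroquinone without touching ketones, alkenes or any stereocentre.

**Compound list**
1 | ethyl pent-4-enoate | C=CCCC(=O)OCC | starting material
2 | diethyl oxalate | CCOC(=O)C(=O)OCC | starting material
3 | diethyl 2-oxo-3-(prop-2-enyl)butanedioate (racemic, enolisable) | CCOC(=O)C(=O)C(CC=C)C(=O)OCC | intermediate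
4 | hydroquinone (benzene-1,4-diol) | Oc1ccc(O)cc1 | starting material
5 | ethyl 6-hydroxy-2-oxo-3-(prop-2-enyl)-2H-chromene-4-carboxylate | CCOC(=O)C1=C(CC=C)C(=O)Oc2ccc(O)cc21 | intermediate
6 | ethyl 5-formyl-6-hydroxy-2-oxo-3-(prop-2-enyl)-2H-chromene-4-carboxylate | CCOC(=O)C1=C(CC=C)C(=O)Oc2ccc(O)c(C=O)c21 | intermediate
7 | ethyl 5-formyl-6-methoxy-2-oxo-3-(prop-2-enyl)-2H-chromene-4-carboxylate | CCOC(=O)C1=C(CC=C)C(=O)Oc2ccc(OC)c(C=O)c21 | intermediate
8 | ethyl 5-formyl-6-methoxy-3-[(E)-3-methyl-4-(trimethylsilyl)but-2-enyl]-2-oxo-2H-chromene-4-carboxylate | CCOC(=O)C1=C(C/C=C(C)/C[Si](C)(C)C)C(=O)Oc2ccc(OC)c(C=O)c21 | intermediate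
9 | ethyl 6-methoxy-5-[(E)-3-methylbuta-1,3-dienyl]-3-[(E)-3-methyl-4-(trimethylsilyl)but-2-enyl]-2-oxo-2H-chromene-4-carboxylate | CCOC(=O)C1=C(C/C=C(C)/C[Si](C)(C)C)C(=O)Oc2ccc(OC)c(/C=C/C(C)=C)c21 | intermediate
10 | vinylcyclobutane photoadduct: benzobicyclo[2.1.1]hexene whose two bridgeheads are the ester-bearing quaternary carbon and the benzylic CH; one one-carbon bridge is the CH carrying the isopropenyl group (both epimers), the other is the quaternary carbon carrying the silylbutenyl chain and the lactone carbonyl (syn to ring A, closed onto the ring A oxygen) | C[Si](C)(C)C/C(C)=C/C[C@]12C(=O)Oc3ccc(OC)c4c3[C@]2(C(=O)OCC)C(C(C)=C)[C@@H]14 | intermediate (not isolated)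
11 | ring C lactone: benzobicyclo[3.2.1]octadiene with CH2–C(CH3)=CH as three-carbon bridge, ethyl ester on the quaternary benzylic bridgehead, and on the one-carbon bridge the lactone carbonyl (syn to ring A) and the silylbutenyl chain (syn to the alkene bridge) | C[Si](C)(C)C/C(C)=C/C[C@]12C(=O)Oc3ccc(OC)c4c3[C@]2(C(=O)OCC)CC(C)=C[C@@H]14 | intermediate
12 | lactol aldehyde: lactol in place of the lactone (both anomers), aldehyde in place of the ester | C[Si](C)(C)C/C(C)=C/C[C@]12C(O)Oc3ccc(OC)c4c3[C@]2(C=O)CC(C)=C[C@@H]14 | intermediate (not isolated)
13 | phenol bis(vinyl carbinol): 1-hydroxyprop-2-enyl groups on the bridge carbon and on the bridgehead (carbinol epimers), free ring A phenol | C[Si](C)(C)C/C(C)=C/C[C@@]1(C(O)C=C)[C@@]2(C(O)C=C)CC(C)=C[C@@H]1c1c(OC)ccc(O)c12 | intermediate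
14 | aryl dimethyl ether bis(vinyl carbinol) | C[Si](C)(C)C/C(C)=C/C[C@@]1(C(O)C=C)[C@@]2(C(O)C=C)CC(C)=C[C@@H]1c1c(OC)ccc(OC)c12 | intermediate
15 | ring D cyclohex-2-ene-1,4-diol (rings A to D, carbinol epimers) | C[Si](C)(C)C/C(C)=C/C[C@@]23C(O)C=CC(O)[C@@]21CC(C)=C[C@@H]3c2c(OC)ccc(OC)c21 | intermediate
16 | ring D ene-1,4-dione (rings A to D, allylsilane chain on the bridge carbon) | C[Si](C)(C)C/C(C)=C/C[C@@]23C(=O)C=CC(=O)[C@@]21CC(C)=C[C@@H]3c2c(OC)ccc(OC)c21 | intermediate
17 | O,O'-dimethyl ether of CNP0287617.1 | C=C(C)[C@H]1C[C@@]23C(=O)[C@@H]1CC(=O)[C@@]21CC(C)=C[C@@H]3c2c(OC)ccc(OC)c21 | intermediate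
18 | ring A quinone of CNP0287617.1 | C=C(C)[C@H]1C[C@@]23C(=O)[C@@H]1CC(=O)[C@@]21CC(C)=C[C@@H]3C2=C1C(=O)C=CC2=O | intermediate (not isolated)
19 | CNP0287617.1 | C=C(C)[C@H]1C[C@@]23C(=O)[C@@H]1CC(=O)[C@@]21CC(C)=C[C@@H]3c2c(O)ccc(O)c21 | target

**Total step count:** 13
**Longest linear sequence:** 13 steps (1 and 2 to 19)

**Steps most likely to fail**

Step 7 (proposed new method). The dienyl chromophore of catalyst-free 9 may be excited alongside the Lewis-acid complex, which would erode the facial selectivity, or the 1,4-diradical may revert so that only E/Z isomerisation is seen. Fallback: the route sets out from 9, which is irradiated at 405 nm with thioxanthen-9-one as triplet sensitiser at ambient temperature. The racemic photoadduct is isolated, that is 10 together with its mirror image, the enantiomeric vinylcyclobutane lactone F1. It is heated in toluene at 110 °C to the racemic ring-expanded lactone, that is 11 together with the enantiomeric ring C lactone F2. Preparative HPLC on a chiral stationary phase separates the two, and the route is rejoined at 11.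

Step 12. The allylsilane may attack the other enone β-carbon (bicyclo[2.2.2]octane closure), show poor exo/endo control at the allyl carbon, or be protodesilylated. Fallback with reversed polarity: the route sets out from 16, whose ene-dione is saturated with Zn in AcOH to the ring D 1,4-diketone F3. N-Bromosuccinimide (CH2Cl2, −78 °C) replaces silicon by bromine to give the allylic bromide F4 (drawn as the primary (E)-4-bromo-3-methylbut-2-enyl isomer). LiN(SiMe3)2 in THF then closes ring E by intramolecular SN2' alkylation of the ketone enolate, and the route is rejoined at 17.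

Step 8. The aluminium hemiacetals may be over-reduced to primary alcohols, or the hindered bridgehead ester may be incompletely reduced before the Grignard reagent is added. Fallback: the route sets out from 11, which LiAlH4 (THF, 0 °C) reduces exhaustively to the phenol diol F5. MeI/K2CO3 gives the aryl dimethyl ether diol F6, Swern oxidation gives the dialdehyde F7, and CH2=CHMgBr adds to both aldehydes; the route is rejoined at 14.

Further compounds
F1 | step 7 | enantiomeric vinylcyclobutane lactone (mirror image of 10) | C[Si](C)(C)C/C(C)=C/C[C@@]12C(=O)Oc3ccc(OC)c4c3[C@@]2(C(=O)OCC)C(C(C)=C)[C@H]14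
F2 | step 7 | enantiomeric ring C lactone (mirror image of 11) | C[Si](C)(C)C/C(C)=C/C[C@@]12C(=O)Oc3ccc(OC)c4c3[C@@]2(C(=O)OCC)CC(C)=C[C@H]14
F3 | step 12 | ring D 1,4-diketone with intact allylsilane chain | C[Si](C)(C)C/C(C)=C/C[C@@]23C(=O)CCC(=O)[C@@]21CC(C)=C[C@@H]3c2c(OC)ccc(OC)c21
F4 | step 12 | allylic bromide with (E)-4-bromo-3-methylbut-2-enyl chain | BrC/C(C)=C/C[C@@]23C(=O)CCC(=O)[C@@]21CC(C)=C[C@@H]3c2c(OC)ccc(OC)c21
F5 | step 8 | phenol diol (hydroxymethyl groups on bridge carbon and bridgehead) | C[Si](C)(C)C/C(C)=C/C[C@@]1(CO)[C@@]2(CO)CC(C)=C[C@@H]1c1c(OC)ccc(O)c12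
F6 | step 8 | aryl dimethyl ether diol | C[Si](C)(C)C/C(C)=C/C[C@@]1(CO)[C@@]2(CO)CC(C)=C[C@@H]1c1c(OC)ccc(OC)c12
F7 | step 8 | dialdehyde | C[Si](C)(C)C/C(C)=C/C[C@@]1(C=O)[C@@]2(C=O)CC(C)=C[C@@H]1c1c(OC)ccc(OC)c12
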